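**Plan**
1. Retrosynthesis (eudesmane numbering: C14 on C10, C15 on C4, C11–C13 on C7): cut the C11–OOH bond together with the C6=C7 shift (singlet-oxygen ene reaction of a 7(11)-en-8-one), then the ester C–O bond at O-3, then both C–O bonds at C3/C4 (cis-dihydroxylation of a C3=C4 alkene), and last the ring-fusion bond C5–C10.
2. The last cut opens the decalin to the ten-membered ring of germacrone, an achiral commercial trienone that already holds all fifteen carbons, the C8 ketone and the C7=C11 isopropylidene group.
3. Enabling feature: in that ten-membered ring the two E alkenes C1=C10 and C4=C5 lie crossed and face to face, with C5 and C10 within bonding distance; protonation at C1 makes C10 a tertiary cation, and attack by C5 leaves a tertiary cation at C4.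
4. Forward: an enantioselective transannular cation–olefin cyclization forms rings A and B at once; dihydroxylation, angeloylation and photooxygenation follow (four steps).
5. Stereochemistry: C5/C10 from a chiral acid that selects one of the two rapidly interconverting mirror-image conformers of germacrone (trans fusion from the E,E geometry); C3/C4 from osmylation anti to the axial C14 methyl; the Z alkene arrives with angelic acid.

Key step: step 1

Assumption: the enantiomer of the acid catalyst that leads to the (5R,10R) series is the one used; the sense of induction cannot be predicted with confidence, so the choice is fixed in a first screen.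

**Step 1**
Reactants: 1 germacrone [(1(10)E,4E)-germacra-1(10),4,7(11)-trien-8-one]
Product: 2 (5R,10R)-eudesma-3,7(11)-dien-8-one (trans-fused; 10-methyl β; H-5 α)
Conditions: IDPi acid HN[P(=NSO2CF3)(O2R*)]2 with R*(OH)2 = 3,3'-bis[3,5-bis(trifluoromethyl)phenyl]-1,1'-bi-2-naphthol (5 mol%, using the enantiomer that gives 2), CH2Cl2/(CF3)2CHOH, −40 °C
Reagents that add atoms: none
Why: Proposed new method: the confined chiral acid protonates C1 of the C1=C10 alkene in the crossed chair–chair conformer while the C4=C5 π bond attacks C10 across the ring, and the tertiary eudesm-4-yl cation, held as an ion pair, then gives up H-3 to the catalyst anion, which regenerates the acid. The closest known reaction types are the achiral acid-mediated transannular cyclization of germacra-1(10),4-dienes (germacrone included) to eudesmanes and the imidodiphosphorimidate-catalysed, protonation-initiated enantioselective cyclization of acyclic polyenes; the enantioselective transannular version is the new element. With respect to the attacking C4=C5 alkene, ring A closes in a 6-endo-trig and ring B in a 6-exo-trig sense through a chair–chair transition state. The trans ring fusion (10-methyl β, H-5 α) follows from anti addition to the two E alkenes, and the absolute configuration at C5 and C10 from the catalyst selecting one of the two enantiomeric, rapidly interconverting planar-chiral conformers of 1, a dynamic kinetic resolution of conformers. The step needs protonation at C1 and not at C5, O-8 or C11, which the substrate secures because only the C10 cation has a π nucleophile within reach while carbonyl protonation is reversible and the cross-conjugated C7=C11 alkene is electron-poor. It also needs proton loss from C3 and not from C15 or C5, which the low temperature and the tight ion pair are meant to favour.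

**Step 2**
Reactants: 2 (5R,10R)-eudesma-3,7(11)-dien-8-one
Product: 3 (3R,4S,5R,10R)-3,4-dihydroxyeudesm-7(11)-en-8-one (3α,4α-diol; 4-methyl β)
Conditions: K2OsO4·2H2O (2 mol%), NMO, acetone/H2O, rt
Reagents that add atoms: N-methylmorpholine N-oxide, C[N+]1([O-])CCOCC1 (oxygen relayed through the osmium catalyst); water, O
Why: Upjohn dihydroxylation: osmium tetroxide should add to the electron-rich trisubstituted C3=C4 alkene and leave the electron-poor tetrasubstituted enone alkene C7=C11 alone, from the α face anti to the axial C14 methyl that shields C4 on the β face, which sets C3 (R) and C4 (S) as the cis α-diol.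

**Step 3**
Reactants: 3 (3R,4S,5R,10R)-3,4-dihydroxyeudesm-7(11)-en-8-one; 4 angelic acid [(Z)-2-methylbut-2-enoic acid]
Product: 6 (3R,4S,5R,10R)-3-angeloyloxy-4-hydroxyeudesm-7(11)-en-8-one, via angeloyl 2,4,6-trichlorobenzoyl mixed anhydride 5 (not isolated)
Conditions: 4, 2,4,6-trichlorobenzoyl chloride, Et3N, toluene, rt; then 3, toluene, 80 °C
Reagents that add atoms: none
Why: Yamaguchi esterification run without DMAP: the secondary axial 3-OH should attack the less hindered angeloyl carbonyl of 5 while the tertiary 4-OH stays free, and the absence of a nucleophilic catalyst avoids the addition–elimination that would turn the Z (angeloyl) into the E (tigloyl) ester; no stereocenter is formed.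

**Step 4**
Reactants: 6 (3R,4S,5R,10R)-3-angeloyloxy-4-hydroxyeudesm-7(11)-en-8-one
Product: 7 (3R,4S,5R,10R)-3-angeloyloxy-4-hydroxy-11-hydroperoxyeudesm-6-en-8-one (target)
Conditions: O2, hν (visible light), tetraphenylporphyrin (cat.), CH2Cl2, 0 °C
Reagents that add atoms: dioxygen, O=O
Why: Schenck ene reaction of singlet oxygen with the s-cis α,β-unsaturated ketone: oxygen should bond to the β-carbon C11 and the axial allylic hydrogen should be taken from C6, the alkyl group geminal to the carbonyl on the α-carbon C7 (gem selectivity of enones), so that the double bond moves to C6=C7; the tetrasubstituted s-cis enone should react much faster than the trisubstituted angelate, and C11 carries two methyl groups, so no stereocenter is created.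

**Compound list**
1 | germacrone, (1(10)E,4E)-germacra-1(10),4,7(11)-trien-8-one | C/C1=C\CC/C(C)=C/CC(=C(C)C)C(=O)C1 | starting material
2 | (5R,10R)-eudesma-3,7(11)-dien-8-one (trans-fused, 10-methyl β, H-5 α) | CC1=CCC[C@]2(C)CC(=O)C(=C(C)C)C[C@@H]12 | intermediate
3 | (3R,4S,5R,10R)-3,4-dihydroxyeudesm-7(11)-en-8-one (3α,4α-diol) | O[C@@H]1CC[C@]2(C)CC(=O)C(=C(C)C)C[C@H]2[C@]1(C)O | intermediate
4 | angelic acid, (Z)-2-methylbut-2-enoic acid | C/C=C(/C)C(=O)O | starting material
5 | angeloyl 2,4,6-trichlorobenzoyl mixed anhydride | C/C=C(/C)C(=O)OC(=O)c1c(Cl)cc(Cl)cc1Cl | intermediate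
6 | (3R,4S,5R,10R)-3-angeloyloxy-4-hydroxyeudesm-7(11)-en-8-one | C/C=C(/C)C(=O)O[C@@H]1CC[C@]2(C)CC(=O)C(=C(C)C)C[C@H]2[C@]1(C)O | intermediate
7 | (3R,4S,5R,10R)-3-angeloyloxy-4-hydroxy-11-hydroperoxyeudesm-6-en-8-one | C/C=C(/C)C(=O)O[C@@H]1CC[C@]2(C)CC(=O)C(C(C)(C)OO)=C[C@H]2[C@]1(C)O | target

Total step count: 4. Longest linear sequence: 4 steps (1 → 2 → 3 → 6 → 7).

**Steps most likely to fail**

Step 1 (proposed new method). The protonation may discriminate poorly between the two mirror-image conformers of 1, and the C4 cation may lose a proton from C15 or C5 as well as from C3. Fallback with known chemistry, setting out from compound 1: the established achiral acid-mediated transannular cyclization (p-TsOH, CH2Cl2, 0 °C) should give racemic eudesma-3,7(11)-dien-8-one F1, which is freed from its double-bond isomers on silica impregnated with AgNO3. Upjohn dihydroxylation as in step 2 should then give racemic 3α,4α-dihydroxyeudesm-7(11)-en-8-one F2. Esterification of its 3-OH with (S)-O-methylmandelic acid (DCC, DMAP, CH2Cl2) should give two diastereomers, the (S)-O-methylmandelate of the (3R,4S,5R,10R)-diol F3 and the (S)-O-methylmandelate of the (3S,4R,5S,10S)-diol F4. These are separated by chromatography, and methanolysis of F3 (K2CO3, MeOH, 0 °C) comes back to the route at compound 3.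

Step 4. Singlet oxygen may also attack the angelate double bond in an ene reaction, or the product may be over-oxidized on long irradiation. Fallback, setting out from compound 3, where no second alkene competes: photooxygenation under the conditions of step 4 should give (3R,4S,5R,10R)-3,4-dihydroxy-11-hydroperoxyeudesm-6-en-8-one F6. Selective silylation of the more acidic and more nucleophilic hydroperoxide (Et3SiCl, imidazole, DMF, 0 °C) should give the 11-triethylsilylperoxy diol F7. Yamaguchi angeloylation of its 3-OH as in step 3, at the lowest workable temperature, should give the 3-angelate of the silyl peroxide F8. Cleavage of the silyl peroxide with HF·pyridine (THF, 0 °C) comes back to the route at compound 7.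

Step 3. The angeloyl group may isomerize from Z to E during activation, and the hindered axial alcohol may be acylated only sluggishly. Fallback, setting out from compound 3, which builds the Z alkene on the substrate: esterification with 2-[bis(2,2,2-trifluoroethoxy)phosphoryl]propanoic acid (EDC·HCl, DMAP, CH2Cl2) should give the 3-O-[2-(bis(2,2,2-trifluoroethoxy)phosphoryl)propanoyl] ester F5, a mixture of epimers at the phosphonate α-carbon. Still–Gennari olefination (KHMDS, 18-crown-6, THF, −78 °C; then acetaldehyde) should give the Z-trisubstituted enoate and comes back to the route at compound 6.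

**Further compounds**
F1 | step 1 | racemic eudesma-3,7(11)-dien-8-one (both enantiomers, trans-fused) | CC1=CCC[C@]2(C)CC(=O)C(=C(C)C)C[C@@H]12.CC1=CCC[C@@]2(C)CC(=O)C(=C(C)C)C[C@H]12
F2 | step 1 | racemic 3α,4α-dihydroxyeudesm-7(11)-en-8-one (both enantiomers) | O[C@@H]1CC[C@]2(C)CC(=O)C(=C(C)C)C[C@H]2[C@]1(C)O.O[C@H]1CC[C@@]2(C)CC(=O)C(=C(C)C)C[C@@H]2[C@@]1(C)O
F3 | step 1 | (S)-O-methylmandelate of (3R,4S,5R,10R)-3,4-dihydroxyeudesm-7(11)-en-8-one (ester at O-3) | CO[C@H](C(=O)O[C@@H]1CC[C@]2(C)CC(=O)C(=C(C)C)C[C@H]2[C@]1(C)O)c1ccccc1
F4 | step 1 | (S)-O-methylmandelate of (3S,4R,5S,10S)-3,4-dihydroxyeudesm-7(11)-en-8-one (ester at O-3) | CO[C@H](C(=O)O[C@H]1CC[C@@]2(C)CC(=O)C(=C(C)C)C[C@@H]2[C@@]1(C)O)c1ccccc1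
F5 | step 3 | (3R,4S,5R,10R)-3-[2-(bis(2,2,2-trifluoroethoxy)phosphoryl)propanoyloxy]-4-hydroxyeudesm-7(11)-en-8-one (epimers at the phosphonate α-carbon) | CC(C(=O)O[C@@H]1CC[C@]2(C)CC(=O)C(=C(C)C)C[C@H]2[C@]1(C)O)P(=O)(OCC(F)(F)F)OCC(F)(F)F
F6 | step 4 | (3R,4S,5R,10R)-3,4-dihydroxy-11-hydroperoxyeudesm-6-en-8-one | O[C@@H]1CC[C@]2(C)CC(=O)C(C(C)(C)OO)=C[C@H]2[C@]1(C)O
F7 | step 4 | (3R,4S,5R,10R)-3,4-dihydroxy-11-(triethylsilylperoxy)eudesm-6-en-8-one | O[C@@H]1CC[C@]2(C)CC(=O)C(C(C)(C)OO[Si](CC)(CC)CC)=C[C@H]2[C@]1(C)O
F8 | step 4 | (3R,4S,5R,10R)-3-angeloyloxy-4-hydroxy-11-(triethylsilylperoxy)eudesm-6-en-8-one | C/C=C(/C)C(=O)O[C@@H]1CC[C@]2(C)CC(=O)C(C(C)(C)OO[Si](CC)(CC)CC)=C[C@H]2[C@]1(C)O
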